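A direct plan would carry ring A as the benzyl-protected aldehyde A1 (4-benzyloxy-2,6-dihydroxy-3,5-dimethoxybenzaldehyde), condense it under HCl with the ω-methoxy ketone A2 to the flavylium chloride A3, oxidise A3 at C4 to the 7-benzyl flavone A4 and hydrogenolyse the benzyl ether. Its weakest steps would be:
- the acid condensation to A3, in which a hexasubstituted aldehyde would have to meet a hindered, electron-rich ketone under conditions that threaten the benzyl ether;
- the oxidation of the flavylium cation at C4, which would depend on a minor C4 pseudobase while water adds mainly at C2 and opens the ring;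
- the benzylation and debenzylation, which would add two steps and no complexity.

The route rests on cutting C4–C4a together with O1–C2: ring A is phloroglucinol itself, whose three equivalent C–H carbons become C4a, C6 and C8 and whose oxygens become O1, 5-OH and 7-OH, while an α-methoxy aroylacetate brings C2, C3, C4, the 3-methoxy group and ring B. The key step, a thermal Mentzer condensation, would acylate the ring carbon and close ring C in one operation, at the final oxidation level and with both phenols free. The two ring A carbons that remain, the only activated C–H sites left, would then be brominated and methoxylated. No flavylium salt, no C4 oxidation and no protecting group would occur.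

Key step: step 2

Remark: the target has no stereocentre; anhydrous phloroglucinol is assumed for the key step, since water would hydrolyse the acylketene to a ketoacid that would lose CO2.

**Step 1**
Reactants: 1 2,4,5-trimethoxybenzoic acid; 2 methyl methoxyacetate
Product: 6 methyl 2-methoxy-3-oxo-3-(2,4,5-trimethoxyphenyl)propanoate (racemic), via acid chloride 3 (not isolated), via lithium ester enolate 4 (not isolated), via lithium ketoester enolate 5 (not isolated)
Conditions: 1, (COCl)2, DMF (cat.), CH2Cl2, 0 °C to rt, concentrate; 2 (2.1 equiv), LiN(i-Pr)2 (2.1 equiv), THF, −78 °C; then 3 in THF, −78 to 0 °C; aq. HCl (1 M)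
Reagents that add atoms: none
Why: Crossed Claisen-type acylation of a lithium ester enolate by an acid chloride, in which the chelated enolate 4 of the α-alkoxy ester should attack 3 at carbon at −78 °C and the second equivalent of 4 should convert the more acidic ketoester into its enolate 5, so that no second acylation occurs; the stereocentre of 6 is formed racemic and disappears in step 2.

**Step 2**
Reactants: 6 methyl 2-methoxy-3-oxo-3-(2,4,5-trimethoxyphenyl)propanoate; 7 phloroglucinol (benzene-1,3,5-triol)
Product: 10 5,7-dihydroxy-3-methoxy-2-(2,4,5-trimethoxyphenyl)-4H-chromen-4-one, via acylketene 8 (not isolated), via triketone 9 (not isolated)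
Conditions: 7 (1.5 equiv), neat melt, Ar, 240 °C (microwave), 15 min, MeOH and H2O distilled off
Reagents that add atoms: none
Why: Mentzer pyrone synthesis, the thermal condensation of a phenol with a β-keto ester. Above about 200 °C ketoester 6 should lose methanol to give acylketene 8, and the ketene carbon is attacked by a ring carbon of phloroglucinol, a vinylogous enol, which forms the C4–C4a bond and, after rearomatisation, triketone 9. A hydroxyl ortho to the new acyl group then adds to the aryl ketone carbonyl in a 6-exo-trig closure that forms the O1–C2 bond, and loss of water completes the pyranone ring C. The closest known reaction type is the solvent-free condensation of phloroglucinol with aroylacetates to 5,7-dihydroxyflavones and of phenols with α-alkyl acetoacetates to 3-alkylchromones, the α-substituent here being methoxy. No stereocentre remains, since the racemic centre of 6 and 9 becomes C3 of the aromatic ring. The step needs C- over O-acylation and chromone over coumarin closure, which should be secured because O-acylation is reversible at this temperature while C-acylation is not, because no acid is present to drive a Pechmann closure onto the ketone that the 2'-methoxy group hinders, and because the three ring carbons of 7 and the two ortho hydroxyls of 9 are equivalent, so that only one flavone can form.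

**Step 3**
Reactants: 10 5,7-dihydroxy-3-methoxy-2-(2,4,5-trimethoxyphenyl)-4H-chromen-4-one
Product: 13 6,8-dibromo-5,7-dihydroxy-3-methoxy-2-(2,4,5-trimethoxyphenyl)-4H-chromen-4-one, via 6-bromo flavone 11 (not isolated), via 8-bromo flavone 12 (not isolated)
Conditions: NBS (2.05 equiv), THF, 0 °C, dark
Reagents that add atoms: N-bromosuccinimide O=C1CCC(=O)N1Br
Why: Electrophilic aromatic bromination, in which C6 and C8, each ortho or para to both free hydroxyls of the phloroglucinol-type ring A, are far more nucleophilic than C3' and C6' of the tri-ether ring B, so that two equivalents of NBS at 0 °C should stop at dibromide 13 whichever monobromide, 11 or 12, forms first.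

**Step 4**
Reactants: 13 6,8-dibromo-5,7-dihydroxy-3-methoxy-2-(2,4,5-trimethoxyphenyl)-4H-chromen-4-one
Product: 16 5,7-dihydroxy-3,6,8-trimethoxy-2-(2,4,5-trimethoxyphenyl)-4H-chromen-4-one (the target), via 8-bromo-6-methoxy flavone 14 (not isolated), via 6-bromo-8-methoxy flavone 15 (not isolated)
Conditions: NaOMe (12 equiv, in MeOH), CuBr (0.5 equiv), DMF, 110 °C, Ar; then aq. HCl (1 M), 0 °C
Reagents that add atoms: sodium methoxide [Na+].[O-]C
Why: Copper-mediated Ullmann-type methanolysis of aryl bromides, the classical exchange used on bromophenols and on 6,8-dibromo-5,7-dihydroxyflavones, in which both bromides, each ortho to a phenoxide, should be replaced by methoxide, and because C6 and C8 end with the same substituent the order of exchange (through 14 or 15) and any base-induced opening and reclosure of ring C lead to the same product after acidification.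

**Compound list**
1 | 2,4,5-trimethoxybenzoic acid | COc1cc(OC)c(C(=O)O)cc1OC | starting material
2 | methyl methoxyacetate (methyl 2-methoxyacetate) | COCC(=O)OC | starting material
3 | 2,4,5-trimethoxybenzoyl chloride (not isolated) | COc1cc(OC)c(C(=O)Cl)cc1OC | intermediate
4 | lithium 1,2-dimethoxyethen-1-olate, enolate geometry immaterial (not isolated) | [Li+].[O-]C(OC)=COC | intermediate
5 | lithium 2,3-dimethoxy-3-oxo-1-(2,4,5-trimethoxyphenyl)prop-1-en-1-olate, enolate geometry immaterial (not isolated) | COC(=O)C(OC)=C([O-])c1cc(OC)c(OC)cc1OC.[Li+] | intermediate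
6 | methyl 2-methoxy-3-oxo-3-(2,4,5-trimethoxyphenyl)propanoate, racemic | COC(C(=O)OC)C(=O)c1cc(OC)c(OC)cc1OC | intermediate
7 | phloroglucinol (benzene-1,3,5-triol) | Oc1cc(O)cc(O)c1 | starting material
8 | 2-methoxy-1-(2,4,5-trimethoxyphenyl)prop-2-ene-1,3-dione, acylketene (not isolated) | COC(=C=O)C(=O)c1cc(OC)c(OC)cc1OC | intermediate
9 | 2-methoxy-1-(2,4,6-trihydroxyphenyl)-3-(2,4,5-trimethoxyphenyl)propane-1,3-dione, racemic (not isolated) | COC(C(=O)c1c(O)cc(O)cc1O)C(=O)c1cc(OC)c(OC)cc1OC | intermediate
10 | 5,7-dihydroxy-3-methoxy-2-(2,4,5-trimethoxyphenyl)-4H-chromen-4-one | COc1cc(OC)c(-c2oc3cc(O)cc(O)c3c(=O)c2OC)cc1OC | intermediate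
11 | 6-bromo-5,7-dihydroxy-3-methoxy-2-(2,4,5-trimethoxyphenyl)-4H-chromen-4-one (not isolated) | COc1cc(OC)c(-c2oc3cc(O)c(Br)c(O)c3c(=O)c2OC)cc1OC | intermediate
12 | 8-bromo-5,7-dihydroxy-3-methoxy-2-(2,4,5-trimethoxyphenyl)-4H-chromen-4-one (not isolated) | COc1cc(OC)c(-c2oc3c(Br)c(O)cc(O)c3c(=O)c2OC)cc1OC | intermediate
13 | 6,8-dibromo-5,7-dihydroxy-3-methoxy-2-(2,4,5-trimethoxyphenyl)-4H-chromen-4-one | COc1cc(OC)c(-c2oc3c(Br)c(O)c(Br)c(O)c3c(=O)c2OC)cc1OC | intermediate
14 | 8-bromo-5,7-dihydroxy-3,6-dimethoxy-2-(2,4,5-trimethoxyphenyl)-4H-chromen-4-one (not isolated) | COc1cc(OC)c(-c2oc3c(Br)c(O)c(OC)c(O)c3c(=O)c2OC)cc1OC | intermediate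
15 | 6-bromo-5,7-dihydroxy-3,8-dimethoxy-2-(2,4,5-trimethoxyphenyl)-4H-chromen-4-one (not isolated) | COc1cc(OC)c(-c2oc3c(OC)c(O)c(Br)c(O)c3c(=O)c2OC)cc1OC | intermediate
16 | 5,7-dihydroxy-3,6,8-trimethoxy-2-(2,4,5-trimethoxyphenyl)-4H-chromen-4-one (5,7-dihydroxy-3,6,8,2',4',5'-hexamethoxyflavone) | COc1cc(OC)c(-c2oc3c(OC)c(O)c(OC)c(O)c3c(=O)c2OC)cc1OC | target

**Step count and risks**
Total step count: 4. Longest linear sequence: 4 steps (1 to 16); phloroglucinol 7 enters at step 2.

Steps most likely to fail:

Step 2 (key step). The ketoester may decompose before the acylketene is trapped at carbon, or the O-acylated phenol may close onto the aryl ketone in the Pechmann sense and give a coumarin. The fallback sets out from 7 and 1 and comes back at 10. Houben–Hoesch acylation of 7 with methoxyacetonitrile (ZnCl2, HCl gas, Et2O, 0 °C) would give 2-methoxy-1-(2,4,6-trihydroxyphenyl)ethan-1-iminium chloride F1, which boiling water would hydrolyse to 2-methoxy-1-(2,4,6-trihydroxyphenyl)ethan-1-one F2. Acid 1 and KOH would give potassium 2,4,5-trimethoxybenzoate F3, which with chloride 3 would give 2,4,5-trimethoxybenzoic anhydride F4. Allan–Robinson fusion of F2 with F4 and F3 (175 °C), followed by KOH in aqueous ethanol to cleave aroyl esters and by acidification, would give 10.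

Step 4. Hot methoxide may open ring C and cleave the resulting β-diketone in a retro-Claisen reaction, or bromine may be lost reductively in competition with the exchange. The fallback sets out from 6 and comes back at 16, and places the methoxy groups on ring A before the heterocycle exists. Methyl 2,4,6-trihydroxybenzoate F5 would be dibrominated (NBS, THF, 0 °C) to methyl 3,5-dibromo-2,4,6-trihydroxybenzoate F6 and methanolysed (NaOMe, CuBr, MeOH/DMF, 110 °C) to methyl 2,4,6-trihydroxy-3,5-dimethoxybenzoate F7. Saponification (degassed aq. NaOH, then HCl) would give 2,4,6-trihydroxy-3,5-dimethoxybenzoic acid F8, which would lose CO2 on warming in water to give 2,4-dimethoxybenzene-1,3,5-triol F9. The Mentzer condensation of F9, whose single free ring carbon lies between two equivalent hydroxyls, with 6 (neat, Ar, 240 °C) would then give 16 directly through acylketene 8 and 1-(2,4,6-trihydroxy-3,5-dimethoxyphenyl)-2-methoxy-3-(2,4,5-trimethoxyphenyl)propane-1,3-dione F10.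

Step 1. The enolate may be acylated at oxygen, or the methoxyacetate may condense with itself before the hindered, electron-rich acid chloride reacts. The fallback sets out from 1 (through chloride 3) and comes back at 6, forming the α C–O bond last. Acylation of Meldrum's acid with 3 (pyridine, CH2Cl2, 0 °C) would give 5-[hydroxy(2,4,5-trimethoxyphenyl)methylidene]-2,2-dimethyl-1,3-dioxane-4,6-dione F11, and methanolysis (MeOH, reflux) would give methyl 3-oxo-3-(2,4,5-trimethoxyphenyl)propanoate F12. Regitz diazo transfer (4-acetamidobenzenesulfonyl azide, Et3N, MeCN) would give methyl 2-diazo-3-oxo-3-(2,4,5-trimethoxyphenyl)propanoate F13. Carbenoid O–H insertion into methanol (Rh2(OAc)4, 1 mol %, MeOH, CH2Cl2, 40 °C) would give 6.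

**Further compounds**
F1 | step 2 | 2-methoxy-1-(2,4,6-trihydroxyphenyl)ethan-1-iminium chloride | COCC(=[NH2+])c1c(O)cc(O)cc1O.[Cl-]
F2 | step 2 | 2-methoxy-1-(2,4,6-trihydroxyphenyl)ethan-1-one | COCC(=O)c1c(O)cc(O)cc1O
F3 | step 2 | potassium 2,4,5-trimethoxybenzoate | COc1cc(OC)c(C(=O)[O-])cc1OC.[K+]
F4 | step 2 | 2,4,5-trimethoxybenzoic anhydride | COc1cc(OC)c(C(=O)OC(=O)c2cc(OC)c(OC)cc2OC)cc1OC
F5 | step 4 | methyl 2,4,6-trihydroxybenzoate | COC(=O)c1c(O)cc(O)cc1O
F6 | step 4 | methyl 3,5-dibromo-2,4,6-trihydroxybenzoate | COC(=O)c1c(O)c(Br)c(O)c(Br)c1O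
F7 | step 4 | methyl 2,4,6-trihydroxy-3,5-dimethoxybenzoate | COC(=O)c1c(O)c(OC)c(O)c(OC)c1O
F8 | step 4 | 2,4,6-trihydroxy-3,5-dimethoxybenzoic acid | O=C(O)c1c(O)c(OC)c(O)c(OC)c1O
F9 | step 4 | 2,4-dimethoxybenzene-1,3,5-triol | COc1c(O)cc(O)c(OC)c1O
F10 | step 4 | 1-(2,4,6-trihydroxy-3,5-dimethoxyphenyl)-2-methoxy-3-(2,4,5-trimethoxyphenyl)propane-1,3-dione, racemic | COC(C(=O)c1c(O)c(OC)c(O)c(OC)c1O)C(=O)c1cc(OC)c(OC)cc1OC
F11 | step 1 | 5-[hydroxy(2,4,5-trimethoxyphenyl)methylidene]-2,2-dimethyl-1,3-dioxane-4,6-dione | COc1cc(OC)c(C(O)=C2C(=O)OC(C)(C)OC2=O)cc1OC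
F12 | step 1 | methyl 3-oxo-3-(2,4,5-trimethoxyphenyl)propanoate | COC(=O)CC(=O)c1cc(OC)c(OC)cc1OC
F13 | step 1 | methyl 2-diazo-3-oxo-3-(2,4,5-trimethoxyphenyl)propanoate | COC(=O)C(=[N+]=[N-])C(=O)c1cc(OC)c(OC)cc1OC
A1 | direct plan | 4-(benzyloxy)-2,6-dihydroxy-3,5-dimethoxybenzaldehyde | O=Cc1c(O)c(OC)c(OCc2ccccc2)c(OC)c1O
A2 | direct plan | 2-methoxy-1-(2,4,5-trimethoxyphenyl)ethan-1-one | COCC(=O)c1cc(OC)c(OC)cc1OC
A3 | direct plan | 7-(benzyloxy)-5-hydroxy-3,6,8-trimethoxy-2-(2,4,5-trimethoxyphenyl)chromenylium chloride | COc1cc(OC)c(-c2[o+]c3c(OC)c(OCc4ccccc4)c(OC)c(O)c3cc2OC)cc1OC.[Cl-]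
A4 | direct plan | 7-(benzyloxy)-5-hydroxy-3,6,8-trimethoxy-2-(2,4,5-trimethoxyphenyl)-4H-chromen-4-one | COc1cc(OC)c(-c2oc3c(OC)c(OCc4ccccc4)c(OC)c(O)c3c(=O)c2OC)cc1OC
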